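**Retrosynthetic overview**
- Lactone numbering O1, C2 (C=O), C3, C4, C5. The C3=CH–aryl alkene is traced back to a C3-aroyl group (β-keto lactone). Ketone reduction, E-selective dehydration and desilylation restore it at the end.
- Key disconnection: the β-keto lactone opens to an acyclic (E)-aryl enone plus the three-atom unit C5–O1–C2, carried by iodomethyl phenyl carbonate. C4–C5 forms by copper-catalysed asymmetric conjugate addition of the derived zinc reagent, and C2–C3 by Dieckmann acylation of the resulting enolate in the same pot.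
- Enabling feature: the exocyclic benzylidene carbon on C3. At the ketone oxidation level it makes C3 and C4 the α- and β-carbons of an enone, so C4 is electrophilic and C3 nucleophilic. This matches the nucleophilic CH2 end and the electrophilic carbonyl end of the O–CH2/C=O unit.
- The enone comes from cross-metathesis of silylated eugenol with an aryl vinyl ketone made from 3-hydroxy-4,5-dimethoxybenzaldehyde.
- Ring order: the γ-butyrolactone is the only ring formed (in the key step); both arenes are bought.

Key step: step 8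

Assumption: the phosphoramidite antipode used is the one that directs addition to the Re face of the enone β-carbon, which gives (R) at C4.

**Step 1**
Reactants: 1 eugenol (4-allyl-2-methoxyphenol)
Product: 2 tert-butyl(4-allyl-2-methoxyphenoxy)dimethylsilane
Conditions: TBSCl, imidazole, DMF, rt
Reagents that add atoms: tert-butyldimethylsilyl chloride, CC(C)(C)[Si](C)(C)Cl
Why: Imidazole-promoted silyl ether formation masks the acidic phenol against the later organometallic steps and leaves the allyl group untouched.

**Step 2**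
Reactants: 3 3-hydroxy-4,5-dimethoxybenzaldehyde
Product: 4 3-(tert-butyldimethylsilyloxy)-4,5-dimethoxybenzaldehyde
Conditions: TBSCl, imidazole, DMF, rt
Reagents that add atoms: tert-butyldimethylsilyl chloride, CC(C)(C)[Si](C)(C)Cl
Why: The same phenol silylation protects the second ring, and the aldehyde is not affected.

**Step 3**
Reactants: 4 3-(tert-butyldimethylsilyloxy)-4,5-dimethoxybenzaldehyde
Product: 5 1-[3-(tert-butyldimethylsilyloxy)-4,5-dimethoxyphenyl]prop-2-en-1-ol (racemic)
Conditions: vinylmagnesium bromide, THF, −78 to 0 °C; aq NH4Cl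
Reagents that add atoms: vinylmagnesium bromide, C=C[Mg]Br
Why: Grignard 1,2-addition to the aryl aldehyde should give the allylic alcohol, whose stereocentre is removed in step 4.

**Step 4**
Reactants: 5 1-[3-(tert-butyldimethylsilyloxy)-4,5-dimethoxyphenyl]prop-2-en-1-ol
Product: 6 1-[3-(tert-butyldimethylsilyloxy)-4,5-dimethoxyphenyl]prop-2-en-1-one
Conditions: DMP, CH2Cl2, 0 °C to rt; used without storage
Reagents that add atoms: none
Why: Dess–Martin oxidation of the benzylic, allylic alcohol should give the aryl vinyl ketone under neutral conditions that do not trigger conjugate addition or polymerisation.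

**Step 5**
Reactants: 2 tert-butyl(4-allyl-2-methoxyphenoxy)dimethylsilane; 6 1-[3-(tert-butyldimethylsilyloxy)-4,5-dimethoxyphenyl]prop-2-en-1-one
Product: 7 (E)-1-[3-(tert-butyldimethylsilyloxy)-4,5-dimethoxyphenyl]-4-[4-(tert-butyldimethylsilyloxy)-3-methoxyphenyl]but-2-en-1-one
Conditions: second-generation Hoveyda–Grubbs catalyst (5 mol%), 1,4-benzoquinone (10 mol%), CH2Cl2, 40 °C
Reagents that add atoms: none
Why: Olefin cross-metathesis of the allylarene with the electron-poor vinyl ketone, which does not homodimerise, should give the E-enone under thermodynamic control, with benzoquinone suppressing alkene migration.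

**Step 6**
Reactants: 8 chloromethyl chloroformate; 9 phenol
Product: 10 chloromethyl phenyl carbonate
Conditions: pyridine, CH2Cl2, 0 °C
Reagents that add atoms: none
Why: O-Acylation of phenol occurs at the chloroformate carbonyl, which is far more electrophilic than the chloromethyl carbon, and should give the mixed carbonate.

**Step 7**
Reactants: 10 chloromethyl phenyl carbonate
Product: 11 iodomethyl phenyl carbonate
Conditions: NaI, acetone, 40 °C, dark
Reagents that add atoms: sodium iodide, [Na+].[I-]
Why: Finkelstein halide exchange at the oxygen-bearing CH2, driven by precipitation of NaCl, should give the iodide needed for iodine–zinc exchange.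

**Step 8**
Reactants: 7 (E)-1-[3-(tert-butyldimethylsilyloxy)-4,5-dimethoxyphenyl]-4-[4-(tert-butyldimethylsilyloxy)-3-methoxyphenyl]but-2-en-1-one; 11 iodomethyl phenyl carbonate
Product: 14 (3S,4R)-3-[3-(tert-butyldimethylsilyloxy)-4,5-dimethoxybenzoyl]-4-[4-(tert-butyldimethylsilyloxy)-3-methoxybenzyl]dihydrofuran-2(3H)-one, via bis[(phenoxycarbonyloxy)methyl]zinc 12 (not isolated), via zinc enolate 13 (not isolated)
Conditions: 11 (4 equiv), Et2Zn (2 equiv), CuI (0.3 mol%), 0 °C, then volatiles off in vacuo; Cu(OTf)2 (3 mol%), phosphoramidite from BINOL and C2-symmetric bis(1-phenylethyl)amine (6 mol%; the diastereomer with the BINOL axis opposite in descriptor to both amine stereocentres, in the antipode that leads to the 4R lactone), 7, toluene, −30 °C to rt; aq NH4Cl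
Reagents that add atoms: none
Why: Proposed new method: iodine–zinc exchange turns 11 into the acyloxymethylzinc 12, and a copper–phosphoramidite catalyst transfers its CH2 group to the β-carbon of enone 7 (conjugate addition) to give zinc enolate 13, whose α-carbon then attacks the phenyl carbonate carbonyl and expels phenoxide (Dieckmann-type acylation), so that C4–C5 and C2–C3 of the lactone form in one pot. The closest known reaction types are the copper–phosphoramidite-catalysed asymmetric conjugate addition of functionalised dialkylzincs to acyclic enones with trapping of the zinc enolate by a carbon electrophile, and the catalytic asymmetric additions of bis(pivaloyloxymethyl)zinc. The lactone closes by 5-exo-trig attack of the enolate carbon on the carbonate carbonyl. The C4 stereocentre is set under reagent control by the chiral ligand on copper (Re-face delivery to the enone β-carbon), while C3 settles trans to the benzyl group through the enolisable β-keto lactone and is erased in step 10. The step needs 1,4- over 1,2-addition, secured by the soft organocopper intermediate; C- over O-acylation, secured by the five- versus seven-membered ring; and cyclisation before protonation, secured by the activated aryl carbonate and by the product being drained as its zinc chelate.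

**Step 9**
Reactants: 14 (3S,4R)-3-[3-(tert-butyldimethylsilyloxy)-4,5-dimethoxybenzoyl]-4-[4-(tert-butyldimethylsilyloxy)-3-methoxybenzyl]dihydrofuran-2(3H)-one
Product: 15 (3S,4R)-3-{[3-(tert-butyldimethylsilyloxy)-4,5-dimethoxyphenyl](hydroxy)methyl}-4-[4-(tert-butyldimethylsilyloxy)-3-methoxybenzyl]dihydrofuran-2(3H)-one (both carbinol epimers)
Conditions: NaBH4, MeOH–THF, −20 °C
Reagents that add atoms: none
Why: Borohydride reduction should take the aryl ketone in preference to the much less electrophilic lactone carbonyl, and both carbinol epimers converge in step 10.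

**Step 10**
Reactants: 15 (3S,4R)-3-{[3-(tert-butyldimethylsilyloxy)-4,5-dimethoxyphenyl](hydroxy)methyl}-4-[4-(tert-butyldimethylsilyloxy)-3-methoxybenzyl]dihydrofuran-2(3H)-one
Product: 17 (R,E)-3-[3-(tert-butyldimethylsilyloxy)-4,5-dimethoxybenzylidene]-4-[4-(tert-butyldimethylsilyloxy)-3-methoxybenzyl]dihydrofuran-2(3H)-one, via mesylate 16 (not isolated)
Conditions: MsCl, Et3N, CH2Cl2, 0 °C; then DBU, rt
Reagents that add atoms: none
Why: Mesylation followed by E1cB elimination through the lactone enolate should give the conjugated exocyclic alkene as the thermodynamically favoured E isomer (aryl trans to the lactone carbonyl), without touching the non-acidic C4 centre.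

**Step 11**
Reactants: 17 (R,E)-3-[3-(tert-butyldimethylsilyloxy)-4,5-dimethoxybenzylidene]-4-[4-(tert-butyldimethylsilyloxy)-3-methoxybenzyl]dihydrofuran-2(3H)-one
Product: 18 (R,E)-3-(3-hydroxy-4,5-dimethoxybenzylidene)-4-(4-hydroxy-3-methoxybenzyl)dihydrofuran-2(3H)-one
Conditions: TBAF, AcOH, THF, 0 °C
Reagents that add atoms: none
Why: Fluoride-mediated desilylation of both aryl silyl ethers, buffered with acetic acid so that phenoxide does not isomerise the exocyclic alkene, should release the target.

**Compound list**
1 | eugenol (4-allyl-2-methoxyphenol) | COc1cc(CC=C)ccc1O | starting material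
2 | tert-butyl(4-allyl-2-methoxyphenoxy)dimethylsilane | COc1cc(CC=C)ccc1O[Si](C)(C)C(C)(C)C | intermediate
3 | 3-hydroxy-4,5-dimethoxybenzaldehyde | COc1cc(C=O)cc(O)c1OC | starting material
4 | 3-(tert-butyldimethylsilyloxy)-4,5-dimethoxybenzaldehyde | COc1cc(C=O)cc(O[Si](C)(C)C(C)(C)C)c1OC | intermediate
5 | 1-[3-(tert-butyldimethylsilyloxy)-4,5-dimethoxyphenyl]prop-2-en-1-ol (racemic) | COc1cc(C(O)C=C)cc(O[Si](C)(C)C(C)(C)C)c1OC | intermediate
6 | 1-[3-(tert-butyldimethylsilyloxy)-4,5-dimethoxyphenyl]prop-2-en-1-one | COc1cc(C(=O)C=C)cc(O[Si](C)(C)C(C)(C)C)c1OC | intermediate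
7 | (E)-1-[3-(tert-butyldimethylsilyloxy)-4,5-dimethoxyphenyl]-4-[4-(tert-butyldimethylsilyloxy)-3-methoxyphenyl]but-2-en-1-one | COc1cc(C/C=C/C(=O)c2cc(O[Si](C)(C)C(C)(C)C)c(OC)c(OC)c2)ccc1O[Si](C)(C)C(C)(C)C | intermediate
8 | chloromethyl chloroformate | ClCOC(=O)Cl | starting material
9 | phenol | Oc1ccccc1 | starting material
10 | chloromethyl phenyl carbonate | ClCOC(=O)Oc1ccccc1 | intermediate
11 | iodomethyl phenyl carbonate | ICOC(=O)Oc1ccccc1 | intermediate
12 | bis[(phenoxycarbonyloxy)methyl]zinc | O=C(OC[Zn]COC(=O)Oc1ccccc1)Oc1ccccc1 | intermediate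
13 | zinc (Z)-enolate of the (R)-configured conjugate adduct | COc1cc(C[C@@H](COC(=O)Oc2ccccc2)/C=C(\O[Zn]COC(=O)Oc2ccccc2)c2cc(O[Si](C)(C)C(C)(C)C)c(OC)c(OC)c2)ccc1O[Si](C)(C)C(C)(C)C | intermediate
14 | (3S,4R)-3-[3-(tert-butyldimethylsilyloxy)-4,5-dimethoxybenzoyl]-4-[4-(tert-butyldimethylsilyloxy)-3-methoxybenzyl]dihydrofuran-2(3H)-one | COc1cc(C[C@H]2COC(=O)[C@@H]2C(=O)c2cc(O[Si](C)(C)C(C)(C)C)c(OC)c(OC)c2)ccc1O[Si](C)(C)C(C)(C)C | intermediate
15 | (3S,4R)-3-{[3-(tert-butyldimethylsilyloxy)-4,5-dimethoxyphenyl](hydroxy)methyl}-4-[4-(tert-butyldimethylsilyloxy)-3-methoxybenzyl]dihydrofuran-2(3H)-one (both carbinol epimers) | COc1cc(C[C@H]2COC(=O)[C@@H]2C(O)c2cc(O[Si](C)(C)C(C)(C)C)c(OC)c(OC)c2)ccc1O[Si](C)(C)C(C)(C)C | intermediate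
16 | methanesulfonate of 15 | COc1cc(C[C@H]2COC(=O)[C@@H]2C(OS(C)(=O)=O)c2cc(O[Si](C)(C)C(C)(C)C)c(OC)c(OC)c2)ccc1O[Si](C)(C)C(C)(C)C | intermediate
17 | (R,E)-3-[3-(tert-butyldimethylsilyloxy)-4,5-dimethoxybenzylidene]-4-[4-(tert-butyldimethylsilyloxy)-3-methoxybenzyl]dihydrofuran-2(3H)-one | COc1cc(C[C@H]2COC(=O)/C2=C/c2cc(O[Si](C)(C)C(C)(C)C)c(OC)c(OC)c2)ccc1O[Si](C)(C)C(C)(C)C | intermediate
18 | (R,E)-3-(3-hydroxy-4,5-dimethoxybenzylidene)-4-(4-hydroxy-3-methoxybenzyl)dihydrofuran-2(3H)-one | COc1cc(C[C@H]2COC(=O)/C2=C/c2cc(O)c(OC)c(OC)c2)ccc1O | target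

**Step count and risks**
Total step count: 11. Longest linear sequence: 8 steps (steps 2, 3, 4, 5, 8, 9, 10 and 11).

Steps most likely to fail:

1. Step 8 (Proposed new method). What may go wrong: slow transfer of the oxygenated methyl group from zinc to copper, loss of enantiofacial control in the conjugate addition, or protonation of the zinc enolate before it acylates. The fallback uses known chemistry only, sets out from 2 and comes back to the route at 15. Hydroboration–oxidation of 2 (9-BBN, THF; NaBO3) should give 3-[4-(tert-butyldimethylsilyloxy)-3-methoxyphenyl]propan-1-ol F1. Oxidation (TEMPO, PhI(OAc)2, MeCN–H2O) should give 3-[4-(tert-butyldimethylsilyloxy)-3-methoxyphenyl]propanoic acid F2. Its pivaloyl mixed anhydride and lithiated (S)-4-benzyloxazolidin-2-one should give the N-acyl oxazolidinone F3. Evans alkylation (NaHMDS, tert-butyl bromoacetate, THF, −78 °C) should give the (R)-configured alkylated imide F4 under auxiliary control. LiBH4 should remove the auxiliary to give the hydroxy tert-butyl ester F5. TsOH in warm toluene should close (R)-4-[4-(tert-butyldimethylsilyloxy)-3-methoxybenzyl]dihydrofuran-2(3H)-one F6. Its lithium enolate (LDA, THF, −78 °C) should add to aldehyde 4 trans to the benzyl group to give 15, which continues with step 10.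

2. Step 5. What may go wrong: ruthenium hydride-induced migration of the allyl double bond of 2 into conjugation before metathesis, self-metathesis of 2, and polymerisation of the vinyl ketone 6. The fallback sets out from 2 and 5 and comes back at 7. Cross-metathesis of 2 with the allylic alcohol 5 (same catalyst) should give the racemic (E)-allylic alcohol F7, which MnO2 in CH2Cl2 should oxidise to 7. The order of oxidation and metathesis is reversed, so the polymerisable vinyl ketone is never handled.

3. Step 10. What may go wrong: incomplete E selectivity in the elimination, and base-induced migration of the exocyclic double bond into the ring, which would erase the C4 stereocentre. The fallback sets out from 14 and comes back at 17. Triflation of the chelated sodium enolate of 14 (NaH, PhNTf2, THF, 0 °C) should give the (Z)-enol triflate F8, with the triflate cis to the lactone carbonyl. Stereoretentive reduction (Pd(OAc)2, PPh3, HCO2H, Bu3N, DMF, 60 °C) should replace the triflate by hydrogen to give 17, with no strong base present after the alkene is formed.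

**Further compounds**
F1 | step 8 | 3-[4-(tert-butyldimethylsilyloxy)-3-methoxyphenyl]propan-1-ol | COc1cc(CCCO)ccc1O[Si](C)(C)C(C)(C)C
F2 | step 8 | 3-[4-(tert-butyldimethylsilyloxy)-3-methoxyphenyl]propanoic acid | COc1cc(CCC(=O)O)ccc1O[Si](C)(C)C(C)(C)C
F3 | step 8 | (S)-4-benzyl-3-{3-[4-(tert-butyldimethylsilyloxy)-3-methoxyphenyl]propanoyl}oxazolidin-2-one | COc1cc(CCC(=O)N2[C@@H](Cc3ccccc3)COC2=O)ccc1O[Si](C)(C)C(C)(C)C
F4 | step 8 | tert-butyl (R)-3-[(S)-4-benzyl-2-oxooxazolidine-3-carbonyl]-4-[4-(tert-butyldimethylsilyloxy)-3-methoxyphenyl]butanoate | COc1cc(C[C@H](CC(=O)OC(C)(C)C)C(=O)N2[C@@H](Cc3ccccc3)COC2=O)ccc1O[Si](C)(C)C(C)(C)C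
F5 | step 8 | tert-butyl (R)-4-[4-(tert-butyldimethylsilyloxy)-3-methoxyphenyl]-3-(hydroxymethyl)butanoate | COc1cc(C[C@H](CC(=O)OC(C)(C)C)CO)ccc1O[Si](C)(C)C(C)(C)C
F6 | step 8 | (R)-4-[4-(tert-butyldimethylsilyloxy)-3-methoxybenzyl]dihydrofuran-2(3H)-one | COc1cc(C[C@H]2COC(=O)C2)ccc1O[Si](C)(C)C(C)(C)C
F7 | step 5 | (E)-1-[3-(tert-butyldimethylsilyloxy)-4,5-dimethoxyphenyl]-4-[4-(tert-butyldimethylsilyloxy)-3-methoxyphenyl]but-2-en-1-ol (racemic) | COc1cc(C/C=C/C(O)c2cc(O[Si](C)(C)C(C)(C)C)c(OC)c(OC)c2)ccc1O[Si](C)(C)C(C)(C)C
F8 | step 10 | (R,Z)-enol triflate of 14 | COc1cc(C[C@H]2COC(=O)/C2=C(\OS(=O)(=O)C(F)(F)F)/c2cc(O[Si](C)(C)C(C)(C)C)c(OC)c(OC)c2)ccc1O[Si](C)(C)C(C)(C)C
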